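## Retrosynthetic overview

1. C2 (R) is the only stereocentre and is cleared first. The flavanone is traced back to flat 5,7-dimethoxy-8-prenylflavone, whose C2=C3 bond is reduced last by a chiral copper hydride.
2. Structural feature used: in ring C the C4 carbonyl carbon stands between C4a of ring A and the C3–C2 pair bearing phenyl ring B, and O1 links C2 to C8a. Hence C4 = CO, C3–C2–Ph = phenylacetylene, and C4a(Br)/C8a(OH) = an ortho-bromophenol.
3. One palladium-catalysed carbonylative alkynylation with 6-endo closure makes C4a–C4, C4–C3 and O1–C2.
4. The bromophenol comes from 3,5-dimethoxyphenol. Bromine goes on one ortho carbon, then prenyl goes on the other by O-(1,1-dimethylpropargyl)ation, semi-hydrogenation and aromatic Claisen rearrangement.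
5. Ring order: rings A and B are bought, ring C is the only ring built (step 5), and C2 is set in step 6.

Key step: step 5

Assumption: the (R)-antipode of DTBM-SEGPHOS is taken as the one that directs hydride to the Si face of C2; the sense of induction should be verified on the first run, and the equally available (S)-ligand used if it proves opposite.

## Route

Step 1
Reactants: 1 3,5-dimethoxyphenol
Product: 2 2-bromo-3,5-dimethoxyphenol
Conditions: NBS (1.0 equiv), CH2Cl2, −78 °C → 0 °C, dark
Reagents that add atoms: N-bromosuccinimide, O=C1CCC(=O)N1Br
Why: Electrophilic aromatic bromination: all three free ring carbons are activated, but the two equivalent carbons ortho to OH are less crowded than C4 between the two methoxy groups, NBS in a non-polar solvent is guided to them by hydrogen bonding to the phenol, and one equivalent of reagent at low temperature should hold the reaction at the monobromide.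

Step 2
Reactants: 2 2-bromo-3,5-dimethoxyphenol; 3 3-chloro-3-methylbut-1-yne
Product: 4 2-bromo-1,5-dimethoxy-3-[(2-methylbut-3-yn-2-yl)oxy]benzene
Conditions: CuCl2·2H2O (1 mol %), DBU (1.3 equiv), MeCN, 0 °C
Reagents that add atoms: 3-chloro-3-methylbut-1-yne (3), CC(C)(Cl)C#C
Why: Copper-catalysed propargylic substitution (O-alkylation of the phenoxide by the copper-activated tertiary propargylic chloride) should form the hindered tertiary aryl ether at 0 °C, far below the temperature of chromene-forming rearrangement, and it leaves the aryl bromide untouched.

Step 3
Reactants: 4 2-bromo-1,5-dimethoxy-3-[(2-methylbut-3-yn-2-yl)oxy]benzene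
Product: 5 2-bromo-1,5-dimethoxy-3-[(2-methylbut-3-en-2-yl)oxy]benzene
Conditions: H2 (1 atm), Pd/CaCO3 poisoned with Pb(OAc)2, quinoline, EtOAc, rt, stopped after 1 equiv H2
Reagents that add atoms: none
Why: Lindlar semi-hydrogenation: the lead- and quinoline-poisoned palladium surface should take the terminal alkyne to the vinyl group and stop there, and it does not hydrogenolyse an electron-rich aryl bromide at 1 atm.

Step 4
Reactants: 5 2-bromo-1,5-dimethoxy-3-[(2-methylbut-3-en-2-yl)oxy]benzene
Product: 7 2-bromo-3,5-dimethoxy-6-(3-methylbut-2-en-1-yl)phenol, via cyclohexadienone 6 (not isolated)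
Conditions: PhNEt2, 140 °C, Ar; cold dilute HCl wash
Reagents that add atoms: none
Why: Aromatic Claisen rearrangement: the [3,3] shift turns the 1,1-dimethylallyl unit into a prenyl group on the only hydrogen-bearing ortho carbon, dienone 6 tautomerises irreversibly to the phenol (a shift to the brominated ortho carbon is reversible and unproductive), and the basic solvent suppresses acid-induced ether cleavage and chroman formation.

Step 5
Reactants: 7 2-bromo-3,5-dimethoxy-6-(3-methylbut-2-en-1-yl)phenol; 8 phenylacetylene; 9 carbon monoxide
Product: 12 5,7-dimethoxy-8-(3-methylbut-2-en-1-yl)-2-phenyl-4H-chromen-4-one (5,7-dimethoxy-8-prenylflavone), via ynone 10 (not isolated), via enaminone 11 (not isolated)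
Conditions: Pd(OAc)2 (3 mol %), di(1-adamantyl)-n-butylphosphine (9 mol %), 8 (1.5 equiv), CO (10 bar), Et2NH (5 equiv), degassed DMF, 110 °C, autoclave
Reagents that add atoms: phenylacetylene (8), C#Cc1ccccc1; carbon monoxide (9), [C-]#[O+]; diethylamine, CCNCC (its atoms stand only in 11 and leave again on ring closure)
Why: Zerovalent palladium bearing the bulky, electron-rich phosphine inserts into the C–Br bond of 7 (the future C4a), CO inserts to give an aroylpalladium bromide, and amine-assisted, copper-free alkynyl transfer from 8 followed by reductive elimination gives ynone 10, which holds the new C4a–C4 and C4–C3 bonds. Diethylamine adds to the phenyl-bearing alkyne carbon of 10 (future C2) to give the push–pull enaminone 11, whose C8a hydroxyl attacks the same carbon and expels the amine, forming O1–C2. The closest known reaction type is the palladium-catalysed carbonylative Sonogashira coupling of ortho-halophenols with terminal alkynes in a secondary amine, which ends in flavones, combined with the carbonylative alkynylation of aryl bromides under Pd(OAc)2 and this phosphine. Ring C closes by a 6-endo-trig addition–elimination on 11, and no stereocentre is formed. The step needs 6-endo (flavone) over 5-exo-dig (aurone) closure, which is secured because 11 keeps C2 as its only electrophilic carbon, and CO insertion over direct alkynylation, which is secured by the CO pressure and by the OH and OMe groups flanking the arylpalladium carbon, since they hinder alkynyl transfer more than uptake of the small CO. The same two ortho groups shield the aroylpalladium from the branched amine, so the slim alkynyl partner should win over amide formation, and the trisubstituted prenyl alkene, meta to the reacting carbon, cannot reach the metal.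

Step 6
Reactants: 12 5,7-dimethoxy-8-(3-methylbut-2-en-1-yl)-2-phenyl-4H-chromen-4-one
Product: 13 (2R)-5,7-dimethoxy-8-(3-methylbut-2-en-1-yl)-2-phenyl-2,3-dihydro-4H-chromen-4-one (target)
Conditions: Cu(OAc)2·H2O (5 mol %), (R)-DTBM-SEGPHOS (5.5 mol %), (EtO)2MeSiH (2 equiv), t-BuOH (2 equiv), toluene, 0 °C → rt; aq NH4Cl work-up, no base
Reagents that add atoms: none
Why: Copper hydride asymmetric conjugate reduction (1,4-hydrosilylation), known for 2-substituted chromones and β,β-disubstituted cyclic enones: the C2-symmetric pocket of the ligated CuH should admit the flat benzopyranone by one face only, so hydride goes to the Si face of C2 and sets the (R) centre, tert-butanol protonates the enolate before it can open by retro-oxa-Michael reaction and turns the catalyst over, and the unactivated trisubstituted prenyl alkene is inert to hydrocupration.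

## Compound list

1 | 3,5-dimethoxyphenol | COc1cc(O)cc(OC)c1 | starting material
2 | 2-bromo-3,5-dimethoxyphenol | COc1cc(O)c(Br)c(OC)c1 | intermediate
3 | 3-chloro-3-methylbut-1-yne | CC(C)(Cl)C#C | starting material
4 | 2-bromo-1,5-dimethoxy-3-[(2-methylbut-3-yn-2-yl)oxy]benzene | COc1cc(OC(C)(C)C#C)c(Br)c(OC)c1 | intermediate
5 | 2-bromo-1,5-dimethoxy-3-[(2-methylbut-3-en-2-yl)oxy]benzene | COc1cc(OC(C)(C)C=C)c(Br)c(OC)c1 | intermediate
6 | 2-bromo-3,5-dimethoxy-6-(3-methylbut-2-en-1-yl)cyclohexa-2,4-dien-1-one (racemic, not isolated) | O=C1C(Br)=C(OC)C=C(OC)C1CC=C(C)C | intermediate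
7 | 2-bromo-3,5-dimethoxy-6-(3-methylbut-2-en-1-yl)phenol | COc1cc(OC)c(Br)c(O)c1CC=C(C)C | intermediate
8 | phenylacetylene | C#Cc1ccccc1 | starting material
9 | carbon monoxide | [C-]#[O+] | starting material
10 | 1-[2-hydroxy-4,6-dimethoxy-3-(3-methylbut-2-en-1-yl)phenyl]-3-phenylprop-2-yn-1-one (not isolated) | COc1cc(OC)c(C(=O)C#Cc2ccccc2)c(O)c1CC=C(C)C | intermediate
11 | (E)-3-(diethylamino)-1-[2-hydroxy-4,6-dimethoxy-3-(3-methylbut-2-en-1-yl)phenyl]-3-phenylprop-2-en-1-one (not isolated; push–pull double bond, geometry labile) | COc1cc(OC)c(C(=O)/C=C(/N(CC)CC)c2ccccc2)c(O)c1CC=C(C)C | intermediate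
12 | 5,7-dimethoxy-8-(3-methylbut-2-en-1-yl)-2-phenyl-4H-chromen-4-one | COc1cc(OC)c2c(c1CC=C(C)C)OC(c1ccccc1)=CC2=O | intermediate
13 | (2R)-5,7-dimethoxy-8-(3-methylbut-2-en-1-yl)-2-phenyl-2,3-dihydro-4H-chromen-4-one | COc1cc(OC)c2c(c1CC=C(C)C)O[C@@H](c1ccccc1)CC2=O | target

## Step count and risks

Total step count: 6. Longest linear sequence: 6 steps (1 → 13).

**First risk, step 5.** Oxidative addition into the electron-rich C–Br bond flanked by OH and OMe may be too slow under CO, so that the catalyst decays. The aroylpalladium may also be intercepted by diethylamine before alkynyl transfer.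

The fallback sets out from 7 and 8 and comes back at 12. C4 is no longer taken from CO gas but is carried in on the alkyne, and C4a–C4 is made by organolithium acylation.
- Phenylacetylene 8 is lithiated (n-BuLi, THF, −78 °C) and acylated with N-methoxy-N-methylcarbamoyl chloride to N-methoxy-N-methyl-3-phenylprop-2-ynamide F1.
- Bromophenol 7 is deprotonated with n-BuLi, submitted to bromine–lithium exchange with t-BuLi (THF, −78 °C) and treated with F1.
- A cold acidic quench should give ynone 10, this time isolated.
- Warming 10 with Et2NH in EtOH should carry it through 11 to 12 by the same 6-endo addition–elimination.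

**Second risk, step 6.** Four processes could spoil this step:
- hydrocupration of the vinylogous ester may be sluggish;
- facial selectivity may be poor;
- the liberated ketone may be reduced further;
- the optical purity may erode through reversible retro-oxa-Michael opening of the enolate.

The fallback sets out from 12 and comes back at 13. Induction in the C–H bond formation is given up, and the configuration is fixed by kinetic resolution.
- Flavone 12 is reduced with the more reactive achiral copper hydride [Cu(OAc)2·H2O, 1,2-bis(diphenylphosphino)benzene, (EtO)2MeSiH, t-BuOH, toluene, rt] to racemic 5,7-dimethoxy-8-(3-methylbut-2-en-1-yl)flavanone F2.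
- Noyori–Ikariya transfer hydrogenation with RuCl(p-cymene)[(S,S)-TsDPEN] (HCO2H/Et3N, EtOAc, rt) is run slightly past half conversion.
- For the (2S)-ketone the catalyst's preference for the (4S)-alcohol matches the substrate's preference for 2,4-cis delivery. That enantiomer should therefore be consumed to (2S,4S)-5,7-dimethoxy-8-(3-methylbut-2-en-1-yl)flavan-4-ol F3.
- The mismatched (2R)-ketone 13 should remain and is separated by chromatography. The prenyl alkene is inert to these conditions.

**Third risk, step 1.** Bromination may stray to C4 or run on to a second bromination.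

The fallback sets out from 1 and comes back at 2. The electrophilic substitution is replaced by directed ortho-metalation.
- Phenol 1 is protected (MOMCl, i-Pr2NEt, CH2Cl2) as 1,3-dimethoxy-5-(methoxymethoxy)benzene F4.
- n-BuLi (THF, 0 °C) should lithiate the carbon between the stronger OMOM director and OMe.
- A quench with BrCH2CH2Br (−78 °C → rt) should give 2-bromo-1,5-dimethoxy-3-(methoxymethoxy)benzene F5.
- HCl in MeOH (40 °C) should release 2. No acid-sensitive prenyl group is present at this stage.

Further compounds
F1 | step 5 | N-methoxy-N-methyl-3-phenylprop-2-ynamide | CON(C)C(=O)C#Cc1ccccc1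
F2 | step 6 | racemic 5,7-dimethoxy-8-(3-methylbut-2-en-1-yl)flavanone | COc1cc(OC)c2c(c1CC=C(C)C)OC(c1ccccc1)CC2=O
F3 | step 6 | (2S,4S)-5,7-dimethoxy-8-(3-methylbut-2-en-1-yl)flavan-4-ol (2,4-cis) | COc1cc(OC)c2c(c1CC=C(C)C)O[C@H](c1ccccc1)C[C@@H]2O
F4 | step 1 | 1,3-dimethoxy-5-(methoxymethoxy)benzene | COCOc1cc(OC)cc(OC)c1
F5 | step 1 | 2-bromo-1,5-dimethoxy-3-(methoxymethoxy)benzene | COCOc1cc(OC)cc(OC)c1Br
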